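Everything rests on opening flavone ring C at two bonds together: O1–C2 and the congested C3–C8 bond to the flavan. The feature exploited is the enol ether O1–C2=C3 of ring C. Stripped of its ring A oxygen and of the aryl group on C3, it is simply the C≡C unit of a 1,3-diarylpropynone. One palladium-catalysed arylative 6-endo-dig cyclisation should therefore close the pyranone and unite both halves in a single operation. Its precursors are the enantiopure (2S)-8-iodoflavan tribenzyl ether and an o-(triisopropylsilyloxy)aryl ynone whose phenoxide is released by fluoride without any proton source. Both fragments stem from 2,4-bis(benzyloxy)-6-hydroxybenzaldehyde, and hydrogenolysis of six benzyl ethers ends the route.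

Key step: step 11

Assumption: the C3–C8 axis carries no stereo label in the target structure, so only flavan C2 is controlled and any slowly interconverting rotamers are treated as one compound.

Step 1
Reactants: 1 2,4,6-trihydroxybenzaldehyde
Product: 2 2,4,6-tris(benzyloxy)benzaldehyde
Conditions: BnBr (3.6 equiv), K2CO3 (4.5 equiv), DMF, rt → 50 °C
Reagents that add atoms: benzyl bromide, BrCc1ccccc1
Why: Williamson ether synthesis in a polar aprotic solvent, where the formyl group tempers the carbon nucleophilicity of the phloroglucinol ring so that O-benzylation should prevail, and the excess of halide carries the two hydrogen-bonded ortho phenols to completion.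

Step 2
Reactants: 2 2,4,6-tris(benzyloxy)benzaldehyde
Product: 3 2,4-bis(benzyloxy)-6-hydroxybenzaldehyde
Conditions: MgBr2·OEt2 (1.2 equiv), toluene/Et2O 6:1, 80 °C; 1 M HCl work-up
Reagents that add atoms: none
Why: Chelation-directed ether cleavage, in which magnesium bridges the formyl oxygen and one ortho ether oxygen, bromide removes only that activated benzyl group by SN2 attack, and the resulting magnesium phenoxide chelate occupies the carbonyl so that the second ortho ether and the para ether should stay.

Step 3
Reactants: 3 2,4-bis(benzyloxy)-6-hydroxybenzaldehyde; 4 4'-benzyloxyacetophenone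
Product: 5 (E)-3-[2,4-bis(benzyloxy)-6-hydroxyphenyl]-1-[4-(benzyloxy)phenyl]prop-2-en-1-one
Conditions: KOH (50 % aq, 8 equiv), EtOH/THF 2:1, rt → 45 °C, dark; AcOH to pH 6 at 0 °C
Reagents that add atoms: none
Why: Claisen–Schmidt condensation (aldol addition, then E1cB loss of water) gives the conjugated (E)-enone under thermodynamic control, with concentrated base and gentle heat offsetting the low electrophilicity of the phenoxide aldehyde and the weak-acid neutralisation avoiding closure of the 2-hydroxychalcone to a flavylium salt.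

Step 4
Reactants: 5 (E)-3-[2,4-bis(benzyloxy)-6-hydroxyphenyl]-1-[4-(benzyloxy)phenyl]prop-2-en-1-one
Product: 6 3-[2,4-bis(benzyloxy)-6-hydroxyphenyl]-1-[4-(benzyloxy)phenyl]propan-1-one
Conditions: H2 (3 atm), RhCl(PPh3)3 (5 mol %), toluene/EtOH 1:1, 40 °C
Reagents that add atoms: none
Why: Homogeneous rhodium-catalysed hydrogenation saturates the disubstituted enone C=C bond while leaving aryl benzyl ethers and the aryl ketone alone, and taking the alkene out first keeps the later hydride step from forming an allylic alcohol that would ionise next to the electron-rich ring.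

Step 5
Reactants: 6 3-[2,4-bis(benzyloxy)-6-hydroxyphenyl]-1-[4-(benzyloxy)phenyl]propan-1-one
Product: 7 (1R)-3-[2,4-bis(benzyloxy)-6-hydroxyphenyl]-1-[4-(benzyloxy)phenyl]propan-1-ol
Conditions: RuCl(p-cymene)[(R,R)-TsDPEN] (1 mol %), HCO2H/NEt3 5:2, EtOAc, 35 °C
Reagents that add atoms: none
Why: Noyori–Ikariya asymmetric transfer hydrogenation, in whose six-membered outer-sphere transition state the aryl group of the ketone lies under the p-cymene ligand (CH/π attraction), so that the (R,R) catalyst hands hydride to the Si face and sets the (R)-carbinol in the sense known for aryl alkyl ketones, while loss of CO2 makes the reduction irreversible.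

Step 6
Reactants: 7 (1R)-3-[2,4-bis(benzyloxy)-6-hydroxyphenyl]-1-[4-(benzyloxy)phenyl]propan-1-ol
Product: 8 (2S)-5,7-bis(benzyloxy)-2-[4-(benzyloxy)phenyl]chroman
Conditions: PPh3 (1.5 equiv), DIAD (1.5 equiv), toluene (0.02 M), −20 → 0 °C
Reagents that add atoms: none
Why: Intramolecular Mitsunobu etherification, in which the phenol displaces the alkoxyphosphonium group in a 6-exo-tet SN2 step with inversion from (R) to (2S), and the cold, weakly polar, dilute medium holds back ionisation of the 4-benzyloxybenzylic centre, elimination and intermolecular etherification.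

Step 7
Reactants: 8 (2S)-5,7-bis(benzyloxy)-2-[4-(benzyloxy)phenyl]chroman
Product: 9 (2S)-5,7-bis(benzyloxy)-2-[4-(benzyloxy)phenyl]-8-iodochroman
Conditions: NIS (1.0 equiv), CH2Cl2, −20 → 0 °C, dark
Reagents that add atoms: N-iodosuccinimide, O=C1CCC(=O)N1I
Why: Electrophilic aromatic iodination goes to ring A as by far the most activated ring, and within it C8, next to the ring oxygen that is tied back in the pyran, is more open than C6 between two freely rotating benzyloxy groups, which is the site preference known for halogenation of 5,7-di-O-benzyl flavan-3-ols, while one equivalent of reagent limits double iodination.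

Step 8
Reactants: 3 2,4-bis(benzyloxy)-6-hydroxybenzaldehyde
Product: 10 2,4-bis(benzyloxy)-6-(triisopropylsilyloxy)benzaldehyde
Conditions: TIPSOTf (1.2 equiv), 2,6-lutidine (2 equiv), CH2Cl2, 0 °C → rt
Reagents that add atoms: triisopropylsilyl triflate, CC(C)[Si](OS(=O)(=O)C(F)(F)F)(C(C)C)C(C)C
Why: O-silylation with a silyl triflate is forceful enough to overcome the hydrogen bond of the phenol to the formyl group, and the bulky silyl ether should outlast acetylide addition and oxidation yet fall readily to fluoride.

Step 9
Reactants: 10 2,4-bis(benzyloxy)-6-(triisopropylsilyloxy)benzaldehyde; 11 1-(benzyloxy)-4-ethynylbenzene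
Product: 13 rac-1-[2,4-bis(benzyloxy)-6-(triisopropylsilyloxy)phenyl]-3-[4-(benzyloxy)phenyl]prop-2-yn-1-ol, via lithium acetylide 12 (not isolated)
Conditions: 11 (1.15 equiv), n-BuLi (1.1 equiv), THF, −78 °C, 30 min; then 10, −78 °C; AcOH/THF quench at −78 °C
Reagents that add atoms: none
Why: 1,2-Addition of a lithium acetylide to an aldehyde, where the cold acidic quench protonates the alkoxide before the neighbouring silyl group can migrate from the phenol oxygen to the carbinol oxygen, and the new carbinol centre may be racemic because the next step erases it.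

Step 10
Reactants: 13 rac-1-[2,4-bis(benzyloxy)-6-(triisopropylsilyloxy)phenyl]-3-[4-(benzyloxy)phenyl]prop-2-yn-1-ol
Product: 14 1-[2,4-bis(benzyloxy)-6-(triisopropylsilyloxy)phenyl]-3-[4-(benzyloxy)phenyl]prop-2-yn-1-one
Conditions: MnO2 (activated, 15 equiv), CH2Cl2, rt
Reagents that add atoms: none
Why: Heterogeneous MnO2 oxidation is selective for benzylic and propargylic alcohols and runs at neutral pH, so neither acid ionisation of the doubly activated carbinol nor loss of the silyl ether should occur.

Step 11
Reactants: 9 (2S)-5,7-bis(benzyloxy)-2-[4-(benzyloxy)phenyl]-8-iodochroman; 14 1-[2,4-bis(benzyloxy)-6-(triisopropylsilyloxy)phenyl]-3-[4-(benzyloxy)phenyl]prop-2-yn-1-one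
Product: 16 hexa-O-benzyl daphnodorin D2, namely 5,7-bis(benzyloxy)-2-[4-(benzyloxy)phenyl]-3-{(2S)-5,7-bis(benzyloxy)-2-[4-(benzyloxy)phenyl]chroman-8-yl}-4H-chromen-4-one, via caesium phenoxide 15 (not isolated)
Conditions: 9 (1.0 equiv), Pd2(dba)3 (5 mol %), SPhos (20 mol %), 1,4-dioxane, 90 °C, 15 min; then CsF (3 equiv, dried), 4 Å MS, 14 (1.3 equiv) added over 5 h, 90 °C
Reagents that add atoms: none
Why: Proposed new method: SPhos-ligated zerovalent palladium inserts into the carbon–iodine bond at C8 of 9 to give an arylpalladium iodide (divalent palladium), while sparingly soluble CsF strips the silyl group from slowly added 14 and releases phenoxide 15 in a medium that holds no proton donor. The phenoxide oxygen attacks the alkyne carbon β to the ketone, either anti to the arylpalladium unit π-bound to the triple bond or by a reversible oxa-Michael addition whose C3 carbanion (a bent vinyl anion, since a six-membered ring cannot hold a true allenolate) is caught by the same palladium species; both paths meet at a chromon-3-yl(aryl)palladium complex, and reductive elimination, pushed by the bulky biarylphosphine, makes the C3–C8 bond and returns zerovalent palladium. The nearest known reaction types are the Cacchi-type oxypalladation/reductive elimination of o-alkynylphenols (and aminopalladation of o-alkynylanilines) with aryl halides, the fluoride- or base-induced 6-endo closure of o-alkynoylphenols to flavones, and the iodocyclisation of o-alkoxyaryl ynones to 3-iodochromones, whereas their union on an ynone with a doubly ortho-oxygenated aryl iodide has not been shown. Pyranone ring C closes in the 6-endo-dig mode through O1–C2 bond formation, no stereocentre is created, and the (2S) centre of 9, remote from both reacting sites and unable to open to a quinone methide while its 4'-oxygen is benzylated, is carried through unchanged. Two selectivities are required: six-membered over five-membered (5-exo, aurone-type) closure, secured by the polarisation of the ynone that the 4-benzyloxyphenyl donor on the β carbon reinforces and by the aprotic medium in which a 5-exo adduct can revert, and arylation instead of protonation at C3, secured by unmasking a silyl ether in place of a free phenol, by dried CsF and molecular sieves, and by keeping 15 scarce next to the preformed arylpalladium iodide. The coupling site on the flavan is settled in advance by the iodide, and letting the electron-rich flavan enter as the halide spares the route an arylmetal partner that would readily lose its metal to a proton.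

Step 12
Reactants: 16 hexa-O-benzyl daphnodorin D2
Product: 17 daphnodorin D2
Conditions: H2 (1 atm), Pd(OH)2/C (20 wt %), THF/MeOH 1:1, rt, followed by LC–MS and filtered once the last benzyl group has gone
Reagents that add atoms: none
Why: Catalytic hydrogenolysis, in which the six primary aryl benzyl ethers cleave much faster than the secondary C2–O1 bond held in the pyran ring breaks or the tetrasubstituted C2=C3 bond of the flavone is reduced, as is usual in the global debenzylation of benzylated flavan-3-ols, and the neutral medium at room temperature avoids a quinone methide ring opening that would scramble C2.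

Compound list
1 | 2,4,6-trihydroxybenzaldehyde | O=Cc1c(O)cc(O)cc1O | starting material
2 | 2,4,6-tris(benzyloxy)benzaldehyde | O=Cc1c(OCc2ccccc2)cc(OCc2ccccc2)cc1OCc1ccccc1 | intermediate
3 | 2,4-bis(benzyloxy)-6-hydroxybenzaldehyde | O=Cc1c(O)cc(OCc2ccccc2)cc1OCc1ccccc1 | intermediate
4 | 4'-benzyloxyacetophenone | CC(=O)c1ccc(OCc2ccccc2)cc1 | starting material
5 | (E)-3-[2,4-bis(benzyloxy)-6-hydroxyphenyl]-1-[4-(benzyloxy)phenyl]prop-2-en-1-one | O=C(/C=C/c1c(O)cc(OCc2ccccc2)cc1OCc1ccccc1)c1ccc(OCc2ccccc2)cc1 | intermediate
6 | 3-[2,4-bis(benzyloxy)-6-hydroxyphenyl]-1-[4-(benzyloxy)phenyl]propan-1-one | O=C(CCc1c(O)cc(OCc2ccccc2)cc1OCc1ccccc1)c1ccc(OCc2ccccc2)cc1 | intermediate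
7 | (1R)-3-[2,4-bis(benzyloxy)-6-hydroxyphenyl]-1-[4-(benzyloxy)phenyl]propan-1-ol | O[C@H](CCc1c(O)cc(OCc2ccccc2)cc1OCc1ccccc1)c1ccc(OCc2ccccc2)cc1 | intermediate
8 | (2S)-5,7-bis(benzyloxy)-2-[4-(benzyloxy)phenyl]chroman | c1c(OCc2ccccc2)cc(OCc2ccccc2)c2c1O[C@H](c1ccc(OCc3ccccc3)cc1)CC2 | intermediate
9 | (2S)-5,7-bis(benzyloxy)-2-[4-(benzyloxy)phenyl]-8-iodochroman | Ic1c(OCc2ccccc2)cc(OCc2ccccc2)c2c1O[C@H](c1ccc(OCc3ccccc3)cc1)CC2 | intermediate
10 | 2,4-bis(benzyloxy)-6-(triisopropylsilyloxy)benzaldehyde | O=Cc1c(O[Si](C(C)C)(C(C)C)C(C)C)cc(OCc2ccccc2)cc1OCc1ccccc1 | intermediate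
11 | 1-(benzyloxy)-4-ethynylbenzene | C#Cc1ccc(OCc2ccccc2)cc1 | starting material
12 | lithium [4-(benzyloxy)phenyl]acetylide (not isolated) | [Li]C#Cc1ccc(OCc2ccccc2)cc1 | intermediate
13 | rac-1-[2,4-bis(benzyloxy)-6-(triisopropylsilyloxy)phenyl]-3-[4-(benzyloxy)phenyl]prop-2-yn-1-ol | OC(C#Cc1ccc(OCc2ccccc2)cc1)c1c(O[Si](C(C)C)(C(C)C)C(C)C)cc(OCc2ccccc2)cc1OCc1ccccc1 | intermediate
14 | 1-[2,4-bis(benzyloxy)-6-(triisopropylsilyloxy)phenyl]-3-[4-(benzyloxy)phenyl]prop-2-yn-1-one | O=C(C#Cc1ccc(OCc2ccccc2)cc1)c1c(O[Si](C(C)C)(C(C)C)C(C)C)cc(OCc2ccccc2)cc1OCc1ccccc1 | intermediate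
15 | caesium 3,5-bis(benzyloxy)-2-{3-[4-(benzyloxy)phenyl]prop-2-ynoyl}phenoxide (not isolated) | [Cs+].[O-]c1cc(OCc2ccccc2)cc(OCc2ccccc2)c1C(=O)C#Cc1ccc(OCc2ccccc2)cc1 | intermediate
16 | hexa-O-benzyl daphnodorin D2 (three benzyl ethers on each half, 2S) | O=c1c(-c2c(OCc3ccccc3)cc(OCc3ccccc3)c3c2O[C@H](c2ccc(OCc4ccccc4)cc2)CC3)c(-c2ccc(OCc3ccccc3)cc2)oc2cc(OCc3ccccc3)cc(OCc3ccccc3)c12 | intermediate
17 | daphnodorin D2, 5,7-dihydroxy-3-[(2S)-5,7-dihydroxy-2-(4-hydroxyphenyl)chroman-8-yl]-2-(4-hydroxyphenyl)-4H-chromen-4-one | O=c1c(-c2c(O)cc(O)c3c2O[C@H](c2ccc(O)cc2)CC3)c(-c2ccc(O)cc2)oc2cc(O)cc(O)c12 | target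

Total step count: 12. Longest linear sequence: 9 steps (steps 1 to 7, then 11 and 12).

The three steps most likely to fail:

**First, step 11.**
- What may go wrong: the cyclised C3 carbanion may be protonated faster than palladium captures it. Oxidative addition into the crowded, electron-rich iodide may lag behind desilylation. Carbopalladation of the alkyne or 5-exo closure may also intrude.
- Scope of the fallback: it takes ring closure and biaryl coupling apart and uses known chemistry only. It sets out from 14 and 9 and comes back at 16.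
- Flavone half: treating 14 with CsF in dry DMF at room temperature and quenching with aqueous NH4Cl should give, by way of 15 and 6-endo closure, 5,7-bis(benzyloxy)-2-[4-(benzyloxy)phenyl]-4H-chromen-4-one F1. Deprotonation at C3 with LiN(iPr)2 (THF, −78 °C) gives the 3-lithioflavone F2, which is quenched with iodine to the 3-iodoflavone F3.
- Flavan half: in parallel, 9 is borylated with pinacolborane (PdCl2(MeCN)2, SPhos, NEt3, dioxane, 80 °C) to the flavan-8-yl pinacol boronate F4.
- Union: Suzuki–Miyaura coupling of F3 and F4 (Pd(OAc)2, SPhos, K3PO4, toluene/H2O, 100 °C) then forms the C3–C8 bond of 16.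

**Second, step 6.**
- What may go wrong: the activated 4-benzyloxybenzylic carbinol may ionise before the phenol attacks. That would erode the enantiomeric purity or lead to elimination to a styrene.
- Scope of the fallback: it never places a leaving group on the benzylic carbon. It sets out from 6 and comes back at 8.
- Sequence: ketone 6 is cyclodehydrated (catalytic p-TsOH, toluene, Dean–Stark trap) to 5,7-bis(benzyloxy)-2-[4-(benzyloxy)phenyl]-4H-chromene F5. Its cyclic enol ether C2=C3 bond is then hydrogenated enantioselectively with an iridium P,N catalyst such as [Ir(cod)(tBu-PHOX)][B(3,5-(CF3)2C6H3)4] (H2 50 bar, CH2Cl2, rt). The ligand antipode is chosen for the (2S) product.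
- Basis: this is the known asymmetric hydrogenation of 2-aryl-4H-chromenes, and it leaves benzyl ethers untouched.

**Third, step 3.**
- What may go wrong: deprotonation of the phenol turns the formyl group into a vinylogous carboxylate. Aldol addition may then stall or revert.
- Scope of the fallback: it replaces the base-driven condensation by a neutral Wittig olefination. The phenol stays protonated and its hydrogen bond activates the aldehyde. It sets out from 4 and 3 and comes back at 5.
- Sequence: ketone 4 is brominated (CuBr2, EtOAc/CHCl3, reflux) to 2-bromo-1-[4-(benzyloxy)phenyl]ethan-1-one F6. PPh3 in toluene converts this into {2-[4-(benzyloxy)phenyl]-2-oxoethyl}triphenylphosphonium bromide F7. Aqueous Na2CO3 liberates the stabilised ylide 1-[4-(benzyloxy)phenyl]-2-(triphenyl-λ5-phosphanylidene)ethan-1-one F8. Heating F8 with 3 in toluene at 90 °C should give the (E)-enone 5.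

Further compounds
F1 | step 11 | 5,7-bis(benzyloxy)-2-[4-(benzyloxy)phenyl]-4H-chromen-4-one | O=c1cc(-c2ccc(OCc3ccccc3)cc2)oc2cc(OCc3ccccc3)cc(OCc3ccccc3)c12
F2 | step 11 | 5,7-bis(benzyloxy)-2-[4-(benzyloxy)phenyl]-3-lithio-4H-chromen-4-one | O=c1c([Li])c(-c2ccc(OCc3ccccc3)cc2)oc2cc(OCc3ccccc3)cc(OCc3ccccc3)c12
F3 | step 11 | 5,7-bis(benzyloxy)-2-[4-(benzyloxy)phenyl]-3-iodo-4H-chromen-4-one | O=c1c(I)c(-c2ccc(OCc3ccccc3)cc2)oc2cc(OCc3ccccc3)cc(OCc3ccccc3)c12
F4 | step 11 | (2S)-5,7-bis(benzyloxy)-2-[4-(benzyloxy)phenyl]-8-(4,4,5,5-tetramethyl-1,3,2-dioxaborolan-2-yl)chroman | CC1(C)OB(OC1(C)C)c1c(OCc2ccccc2)cc(OCc2ccccc2)c2c1O[C@H](c1ccc(OCc3ccccc3)cc1)CC2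
F5 | step 6 | 5,7-bis(benzyloxy)-2-[4-(benzyloxy)phenyl]-4H-chromene | C1(c2ccc(OCc3ccccc3)cc2)=CCc2c(OCc3ccccc3)cc(OCc3ccccc3)cc2O1
F6 | step 3 | 2-bromo-1-[4-(benzyloxy)phenyl]ethan-1-one | O=C(CBr)c1ccc(OCc2ccccc2)cc1
F7 | step 3 | {2-[4-(benzyloxy)phenyl]-2-oxoethyl}triphenylphosphonium bromide | [Br-].O=C(C[P+](c1ccccc1)(c1ccccc1)c1ccccc1)c1ccc(OCc2ccccc2)cc1
F8 | step 3 | 1-[4-(benzyloxy)phenyl]-2-(triphenyl-λ5-phosphanylidene)ethan-1-one | O=C(C=P(c1ccccc1)(c1ccccc1)c1ccccc1)c1ccc(OCc2ccccc2)cc1
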